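The α‑methylene‑γ‑butyrolactone (ring O–C12–C11–C7–C6; germacranolide numbering) is disconnected at O–C6 and C11–C7. The step exploits that C6 is allylic to the C4=C5 alkene of the ten‑membered ring: a γ‑alkenyl lactone is the retron of a diene carbo‑oxygenation. 2‑Bromoacrylic acid and an acyclic (4E,6E)‑diene should give, in one palladium‑catalysed Heck insertion/allylic substitution cascade, both bonds, the C6 and C7 stereocentres and the exocyclic methylene. The precursor is a tetraene whose C8 and C9 oxygen stereocentres come from an alkoxyallylboration of a dienal; the ten‑membered ring is then closed by metathesis at C1=C10.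

Key step: step 10

Remark: germacranolide numbering is used throughout (ring C1–C10, C14 on C10, C15 on C4, lactone C11/C12/C13, lactone oxygen on C6); both ring alkenes are ring‑cis (C2 cis to C9, C3 cis to C6); compounds 1, 2, 5, 9, 11, 17 and 21 are taken as commercial.

Step 1
Reactants: 1 (tert‑butyldimethylsilyloxy)acetaldehyde; 2 but‑3‑enylmagnesium bromide
Product: 3 1‑(tert‑butyldimethylsilyloxy)hex‑5‑en‑2‑ol (racemic)
Conditions: THF, −78 to 0 °C; then H2O
Reagents that add atoms: none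
Why: Grignard addition to the aldehyde should give the secondary alcohol, whose racemic centre is removed in step 2.

Step 2
Reactants: 3 1‑(tert‑butyldimethylsilyloxy)hex‑5‑en‑2‑ol
Product: 4 1‑(tert‑butyldimethylsilyloxy)hex‑5‑en‑2‑one
Conditions: Dess–Martin periodinane, CH2Cl2, rt
Reagents that add atoms: none
Why: Dess–Martin oxidation of a secondary alcohol is neutral and should leave the silyl ether and the terminal alkene untouched.

Step 3
Reactants: 4 1‑(tert‑butyldimethylsilyloxy)hex‑5‑en‑2‑one; 5 ethyl (triphenylphosphoranylidene)acetate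
Product: 6 ethyl (2E)‑3‑[(tert‑butyldimethylsilyloxy)methyl]hepta‑2,6‑dienoate
Conditions: toluene, 110 °C
Reagents that add atoms: none
Why: Wittig olefination of an α‑alkoxy ketone with a stabilised ylide should place the ester trans to the silyloxymethyl group (2E, ester cis to the butenyl chain), the minor isomer being removed by chromatography.

Step 4
Reactants: 6 ethyl (2E)‑3‑[(tert‑butyldimethylsilyloxy)methyl]hepta‑2,6‑dienoate
Product: 7 (2E)‑3‑[(tert‑butyldimethylsilyloxy)methyl]hepta‑2,6‑dien‑1‑ol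
Conditions: iBu2AlH (2.2 equiv), CH2Cl2, −78 °C; then aq. potassium sodium tartrate
Reagents that add atoms: none
Why: 1,2‑Reduction of the enoate with iBu2AlH should give the allylic alcohol without touching the alkene geometry.

Step 5
Reactants: 7 (2E)‑3‑[(tert‑butyldimethylsilyloxy)methyl]hepta‑2,6‑dien‑1‑ol
Product: 8 (2E)‑3‑[(tert‑butyldimethylsilyloxy)methyl]hepta‑2,6‑dienal
Conditions: MnO2, CH2Cl2, rt
Reagents that add atoms: none
Why: MnO2 oxidation is selective for the allylic alcohol and should give the enal without E/Z isomerisation.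

Step 6
Reactants: 8 (2E)‑3‑[(tert‑butyldimethylsilyloxy)methyl]hepta‑2,6‑dienal; 9 (triphenylphosphoranylidene)acetaldehyde
Product: 10 (2E,4E)‑5‑[(tert‑butyldimethylsilyloxy)methyl]nona‑2,4,8‑trienal
Conditions: toluene, 80 °C (1.1 equiv of 9)
Reagents that add atoms: none
Why: Wittig two‑carbon homologation with the formyl‑stabilised ylide should give the E‑configured new alkene (C6=C7), and the less electrophilic dienal product should resist a second homologation at this stoichiometry.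

Step 7
Reactants: 11 2‑methylenepropane‑1,3‑diol
Product: 12 3‑(methoxymethoxy)‑2‑[(methoxymethoxy)methyl]prop‑1‑ene
Conditions: NaH, MOMCl, THF, 0 °C to rt
Reagents that add atoms: chloromethyl methyl ether, COCCl
Why: Williamson‑type acetalisation of both primary hydroxyl groups gives the symmetrical bis‑MOM allyl ether needed for directed metalation.

Step 8
Reactants: 10 (2E,4E)‑5‑[(tert‑butyldimethylsilyloxy)methyl]nona‑2,4,8‑trienal; 12 3‑(methoxymethoxy)‑2‑[(methoxymethoxy)methyl]prop‑1‑ene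
Product: 15 (3S,4S,5E,7E)‑8‑[(tert‑butyldimethylsilyloxy)methyl]‑3‑(methoxymethoxy)‑2‑[(methoxymethoxy)methyl]dodeca‑1,5,7,11‑tetraen‑4‑ol, via allyllithium 13 (not isolated), via allylborane 14 (not isolated)
Conditions: 12, sBuLi, THF, −78 °C; (+)‑Ipc2BOMe (from (−)‑α‑pinene); BF3·OEt2; then 10, −78 °C; NaOH, H2O2, 0 °C
Reagents that add atoms: none
Why: Brown alkoxyallylboration, in which lithiation α to oxygen gives the chelated allyllithium with oxygen cis to the metalated CH2, the derived allylborane reacts through a chair (Zimmerman–Traxler) transition state to give the 8,9‑syn product, and the isopinocampheyl groups select the re face of the aldehyde, so that C8 and C9 are both set S.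

Step 9
Reactants: 15 (3S,4S,5E,7E)‑8‑[(tert‑butyldimethylsilyloxy)methyl]‑3‑(methoxymethoxy)‑2‑[(methoxymethoxy)methyl]dodeca‑1,5,7,11‑tetraen‑4‑ol
Product: 16 (3S,4S,5E,7E)‑8‑[(tert‑butyldimethylsilyloxy)methyl]‑3‑(methoxymethoxy)‑2‑[(methoxymethoxy)methyl]‑4‑(triethylsilyloxy)dodeca‑1,5,7,11‑tetraene
Conditions: TESCl, imidazole, DMF, 0 °C
Reagents that add atoms: chlorotriethylsilane, CC[Si](Cl)(CC)CC
Why: Silylation turns the dienylic C8 hydroxyl into an ether that cannot be ionised by palladium and that acts as the bulky polar group for 1,2‑induction in step 10.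

Step 10
Reactants: 16 (3S,4S,5E,7E)‑8‑[(tert‑butyldimethylsilyloxy)methyl]‑3‑(methoxymethoxy)‑2‑[(methoxymethoxy)methyl]‑4‑(triethylsilyloxy)dodeca‑1,5,7,11‑tetraene; 17 2‑bromoacrylic acid
Product: 18 (4S,5R)‑5‑[(1E)‑2‑[(tert‑butyldimethylsilyloxy)methyl]hexa‑1,5‑dien‑1‑yl]‑4‑[(1S,2S)‑2‑(methoxymethoxy)‑3‑[(methoxymethoxy)methyl]‑1‑(triethylsilyloxy)but‑3‑en‑1‑yl]‑3‑methylideneoxolan‑2‑one
Conditions: Pd(OAc)2 (10 mol %), PPh3 (20 mol %), Ag2CO3 (1.5 equiv), DMF, 60 °C, slow addition of 17 (1.3 equiv)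
Reagents that add atoms: none
Why: Oxidative addition of zerovalent palladium to the C–Br bond of 17 gives a 1‑carboxyvinylpalladium species that adds syn across C6=C7 of the diene with the vinyl carbon going to the less substituted terminus C7 (C11–C7 bond), and the resulting η3‑allylpalladium unit over C6–C5–C4 is captured at C6 by the tethered carboxylate (O–C6 bond) with release of zerovalent palladium. The closest known reaction type is the Larock heteroannulation of 1,3‑dienes with organic halides that carry an O–H or N–H group (Heck insertion followed by Tsuji–Trost‑type C–O bond formation). The lactone closes in a 5‑exo mode at the allyl terminus C6, since closure at C4 would need a seven‑membered ring at a fully substituted carbon. C7 is set by 1,2‑induction from C8: with H8 eclipsing the diene, insertion should occur anti to the C8–OSiEt3 bond (Felkin–Anh type), which gives the 7,8‑anti relation of the target. C6 is set by delivery of the palladium‑bound carboxylate to the face that carries palladium under halide‑free conditions (net syn addition to the 6E alkene, hence the trans‑lactone), backed by equilibration of any cis‑lactone through re‑ionisation of the allylic C6–O bond, while the 4E geometry is kept because the disubstituted allyl terminus C4 cannot rotate without a tertiary σ‑palladium intermediate. The step needs chemoselectivity for the conjugated diene over the terminal and the 1,1‑disubstituted alkenes and regioselectivity for C7 over C4, which the higher reactivity of conjugated dienes in carbopalladation, the slow addition of 17 and the full substitution at C4 should secure.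

Step 11
Reactants: 18 (4S,5R)‑5‑[(1E)‑2‑[(tert‑butyldimethylsilyloxy)methyl]hexa‑1,5‑dien‑1‑yl]‑4‑[(1S,2S)‑2‑(methoxymethoxy)‑3‑[(methoxymethoxy)methyl]‑1‑(triethylsilyloxy)but‑3‑en‑1‑yl]‑3‑methylideneoxolan‑2‑one
Product: 19 (1(10)Z,4E,6R,7S,8S,9S)‑15‑(tert‑butyldimethylsilyloxy)‑9,14‑bis(methoxymethoxy)‑8‑(triethylsilyloxy)germacra‑1(10),4,11(13)‑trien‑12,6‑olide
Conditions: second‑generation Hoveyda–Grubbs catalyst [RuCl2(H2IMes)(=CH–C6H4‑2‑OiPr)] (15 mol %), 1,4‑benzoquinone (30 mol %), toluene (1 mM), 90 °C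
Reagents that add atoms: none
Why: Ring‑closing metathesis between the terminal C1 vinyl group and the 1,1‑disubstituted C10 alkene should give the ring‑cis trisubstituted alkene that ten‑membered rings favour, whereas closure onto the α‑methylene group would need a strained bridgehead alkene.

Step 12
Reactants: 19 (1(10)Z,4E,6R,7S,8S,9S)‑15‑(tert‑butyldimethylsilyloxy)‑9,14‑bis(methoxymethoxy)‑8‑(triethylsilyloxy)germacra‑1(10),4,11(13)‑trien‑12,6‑olide
Product: 20 (1(10)Z,4E,6R,7R,8S,9S)‑15‑(tert‑butyldimethylsilyloxy)‑8‑hydroxy‑9,14‑bis(methoxymethoxy)germacra‑1(10),4,11(13)‑trien‑12,6‑olide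
Conditions: PPTS, MeOH/CH2Cl2, 0 °C
Reagents that add atoms: none
Why: Acid‑catalysed methanolysis should cleave the secondary triethylsilyl ether much faster than the primary tert‑butyldimethylsilyl ether or the MOM acetals.

Step 13
Reactants: 20 (1(10)Z,4E,6R,7R,8S,9S)‑15‑(tert‑butyldimethylsilyloxy)‑8‑hydroxy‑9,14‑bis(methoxymethoxy)germacra‑1(10),4,11(13)‑trien‑12,6‑olide; 21 (S)‑2‑methylbutanoic acid
Product: 22 (1(10)Z,4E,6R,7S,8S,9S)‑15‑(tert‑butyldimethylsilyloxy)‑9,14‑bis(methoxymethoxy)‑8‑[(2S)‑2‑methylbutanoyloxy]germacra‑1(10),4,11(13)‑trien‑12,6‑olide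
Conditions: DCC, DMAP (10 mol %), CH2Cl2, 0 °C to rt
Reagents that add atoms: none
Why: Steglich esterification acylates the only free hydroxyl group with retention at C8 and, with catalytic DMAP at low temperature, should not racemise the α‑centre of the acid.

Step 14
Reactants: 22 (1(10)Z,4E,6R,7S,8S,9S)‑15‑(tert‑butyldimethylsilyloxy)‑9,14‑bis(methoxymethoxy)‑8‑[(2S)‑2‑methylbutanoyloxy]germacra‑1(10),4,11(13)‑trien‑12,6‑olide
Product: 23 (1(10)Z,4E,6R,7S,8S,9S)‑15‑(tert‑butyldimethylsilyloxy)‑9,14‑dihydroxy‑8‑[(2S)‑2‑methylbutanoyloxy]germacra‑1(10),4,11(13)‑trien‑12,6‑olide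
Conditions: Me2BBr (5 equiv), CH2Cl2, −78 °C; then aq. NaHCO3
Reagents that add atoms: none
Why: Lewis‑acid cleavage of the two MOM acetals with Me2BBr at low temperature should spare the esters, the lactone and the silyl ether.

Step 15
Reactants: 23 (1(10)Z,4E,6R,7S,8S,9S)‑15‑(tert‑butyldimethylsilyloxy)‑9,14‑dihydroxy‑8‑[(2S)‑2‑methylbutanoyloxy]germacra‑1(10),4,11(13)‑trien‑12,6‑olide
Product: 24 (1(10)E,4E,6R,7S,8S,9S)‑15‑(tert‑butyldimethylsilyloxy)‑9‑hydroxy‑8‑[(2S)‑2‑methylbutanoyloxy]‑14‑oxogermacra‑1(10),4,11(13)‑trien‑12,6‑olide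
Conditions: TEMPO (20 mol %), PhI(OAc)2 (1.2 equiv), CH2Cl2, rt
Reagents that add atoms: none
Why: The oxoammonium‑mediated (TEMPO) oxidation is selective for the primary allylic C14 alcohol over the hindered secondary C9 alcohol and should give the enal directly.

Step 16
Reactants: 24 (1(10)E,4E,6R,7S,8S,9S)‑15‑(tert‑butyldimethylsilyloxy)‑9‑hydroxy‑8‑[(2S)‑2‑methylbutanoyloxy]‑14‑oxogermacra‑1(10),4,11(13)‑trien‑12,6‑olide
Product: 25 (1(10)E,4E,6R,7S,8S,9S)‑9‑acetoxy‑15‑(tert‑butyldimethylsilyloxy)‑8‑[(2S)‑2‑methylbutanoyloxy]‑14‑oxogermacra‑1(10),4,11(13)‑trien‑12,6‑olide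
Conditions: Ac2O, pyridine, CH2Cl2, 0 °C
Reagents that add atoms: acetic anhydride, CC(=O)OC(C)=O
Why: Acetylation of the only free hydroxyl group under mildly basic conditions should outrun 1,2‑acyl migration from O8 and keeps O15 masked.

Step 17
Reactants: 25 (1(10)E,4E,6R,7S,8S,9S)‑9‑acetoxy‑15‑(tert‑butyldimethylsilyloxy)‑8‑[(2S)‑2‑methylbutanoyloxy]‑14‑oxogermacra‑1(10),4,11(13)‑trien‑12,6‑olide
Product: 26 (1(10)E,4E,6R,7S,8S,9S)‑9‑acetoxy‑15‑hydroxy‑8‑[(2S)‑2‑methylbutanoyloxy]‑14‑oxogermacra‑1(10),4,11(13)‑trien‑12,6‑olide (CNP0247637.6)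
Conditions: HF·pyridine, pyridine, THF, 0 °C
Reagents that add atoms: none
Why: Buffered fluoride desilylation should free the primary C15 alcohol without touching the enal, the two esters or the α‑methylene lactone.

Compound list

1 | (tert‑butyldimethylsilyloxy)acetaldehyde | O=CCO[Si](C)(C)C(C)(C)C | starting material
2 | but‑3‑enylmagnesium bromide | C=CCC[Mg]Br | starting material
3 | 1‑(tert‑butyldimethylsilyloxy)hex‑5‑en‑2‑ol (racemic) | C=CCCC(O)CO[Si](C)(C)C(C)(C)C | intermediate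
4 | 1‑(tert‑butyldimethylsilyloxy)hex‑5‑en‑2‑one | C=CCCC(=O)CO[Si](C)(C)C(C)(C)C | intermediate
5 | ethyl (triphenylphosphoranylidene)acetate | CCOC(=O)C=P(c1ccccc1)(c1ccccc1)c1ccccc1 | starting material
6 | ethyl (2E)‑3‑[(tert‑butyldimethylsilyloxy)methyl]hepta‑2,6‑dienoate | C=CCC/C(CO[Si](C)(C)C(C)(C)C)=C\C(=O)OCC | intermediate
7 | (2E)‑3‑[(tert‑butyldimethylsilyloxy)methyl]hepta‑2,6‑dien‑1‑ol | C=CCC/C(CO[Si](C)(C)C(C)(C)C)=C\CO | intermediate
8 | (2E)‑3‑[(tert‑butyldimethylsilyloxy)methyl]hepta‑2,6‑dienal | C=CCC/C(CO[Si](C)(C)C(C)(C)C)=C\C=O | intermediate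
9 | (triphenylphosphoranylidene)acetaldehyde | O=CC=P(c1ccccc1)(c1ccccc1)c1ccccc1 | starting material
10 | (2E,4E)‑5‑[(tert‑butyldimethylsilyloxy)methyl]nona‑2,4,8‑trienal | C=CCC/C(CO[Si](C)(C)C(C)(C)C)=C\C=C\C=O | intermediate
11 | 2‑methylenepropane‑1,3‑diol | C=C(CO)CO | starting material
12 | 3‑(methoxymethoxy)‑2‑[(methoxymethoxy)methyl]prop‑1‑ene | C=C(COCOC)COCOC | intermediate
13 | {3‑(methoxymethoxy)‑2‑[(methoxymethoxy)methyl]allyl}lithium, oxygen cis to CH2Li (not isolated) | [Li]C/C(COCOC)=C\OCOC | intermediate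
14 | B‑{3‑(methoxymethoxy)‑2‑[(methoxymethoxy)methyl]allyl}bis(isopinocampheyl)borane, Ipc from (−)‑α‑pinene, oxygen cis to CH2B (not isolated) | B(C/C(COCOC)=C\OCOC)([C@H]1C[C@H]2C[C@@H]([C@@H]1C)C2(C)C)[C@H]1C[C@H]2C[C@@H]([C@@H]1C)C2(C)C | intermediate
15 | (3S,4S,5E,7E)‑8‑[(tert‑butyldimethylsilyloxy)methyl]‑3‑(methoxymethoxy)‑2‑[(methoxymethoxy)methyl]dodeca‑1,5,7,11‑tetraen‑4‑ol | C=CCC/C(CO[Si](C)(C)C(C)(C)C)=C\C=C\[C@H](O)[C@@H](OCOC)C(=C)COCOC | intermediate
16 | (3S,4S,5E,7E)‑8‑[(tert‑butyldimethylsilyloxy)methyl]‑3‑(methoxymethoxy)‑2‑[(methoxymethoxy)methyl]‑4‑(triethylsilyloxy)dodeca‑1,5,7,11‑tetraene | C=CCC/C(CO[Si](C)(C)C(C)(C)C)=C\C=C\[C@H](O[Si](CC)(CC)CC)[C@@H](OCOC)C(=C)COCOC | intermediate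
17 | 2‑bromoacrylic acid | C=C(Br)C(=O)O | starting material
18 | (4S,5R)‑5‑[(1E)‑2‑[(tert‑butyldimethylsilyloxy)methyl]hexa‑1,5‑dien‑1‑yl]‑4‑[(1S,2S)‑2‑(methoxymethoxy)‑3‑[(methoxymethoxy)methyl]‑1‑(triethylsilyloxy)but‑3‑en‑1‑yl]‑3‑methylideneoxolan‑2‑one | C=CCC/C(CO[Si](C)(C)C(C)(C)C)=C\[C@H]1OC(=O)C(=C)[C@@H]1[C@H](O[Si](CC)(CC)CC)[C@@H](OCOC)C(=C)COCOC | intermediate
19 | (1(10)Z,4E,6R,7S,8S,9S)‑15‑(tert‑butyldimethylsilyloxy)‑9,14‑bis(methoxymethoxy)‑8‑(triethylsilyloxy)germacra‑1(10),4,11(13)‑trien‑12,6‑olide | C=C1C(=O)O[C@@H]2/C=C(/CO[Si](C)(C)C(C)(C)C)CC/C=C(/COCOC)[C@H](OCOC)[C@@H](O[Si](CC)(CC)CC)[C@@H]12 | intermediate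
20 | (1(10)Z,4E,6R,7R,8S,9S)‑15‑(tert‑butyldimethylsilyloxy)‑8‑hydroxy‑9,14‑bis(methoxymethoxy)germacra‑1(10),4,11(13)‑trien‑12,6‑olide | C=C1C(=O)O[C@@H]2/C=C(/CO[Si](C)(C)C(C)(C)C)CC/C=C(/COCOC)[C@H](OCOC)[C@@H](O)[C@@H]12 | intermediate
21 | (S)‑2‑methylbutanoic acid | CC[C@H](C)C(=O)O | starting material
22 | (1(10)Z,4E,6R,7S,8S,9S)‑15‑(tert‑butyldimethylsilyloxy)‑9,14‑bis(methoxymethoxy)‑8‑[(2S)‑2‑methylbutanoyloxy]germacra‑1(10),4,11(13)‑trien‑12,6‑olide | C=C1C(=O)O[C@@H]2/C=C(/CO[Si](C)(C)C(C)(C)C)CC/C=C(/COCOC)[C@H](OCOC)[C@@H](OC(=O)[C@@H](C)CC)[C@@H]12 | intermediate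
23 | (1(10)Z,4E,6R,7S,8S,9S)‑15‑(tert‑butyldimethylsilyloxy)‑9,14‑dihydroxy‑8‑[(2S)‑2‑methylbutanoyloxy]germacra‑1(10),4,11(13)‑trien‑12,6‑olide | C=C1C(=O)O[C@@H]2/C=C(/CO[Si](C)(C)C(C)(C)C)CC/C=C(/CO)[C@H](O)[C@@H](OC(=O)[C@@H](C)CC)[C@@H]12 | intermediate
24 | (1(10)E,4E,6R,7S,8S,9S)‑15‑(tert‑butyldimethylsilyloxy)‑9‑hydroxy‑8‑[(2S)‑2‑methylbutanoyloxy]‑14‑oxogermacra‑1(10),4,11(13)‑trien‑12,6‑olide | C=C1C(=O)O[C@@H]2/C=C(/CO[Si](C)(C)C(C)(C)C)CC/C=C(/C=O)[C@H](O)[C@@H](OC(=O)[C@@H](C)CC)[C@@H]12 | intermediate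
25 | (1(10)E,4E,6R,7S,8S,9S)‑9‑acetoxy‑15‑(tert‑butyldimethylsilyloxy)‑8‑[(2S)‑2‑methylbutanoyloxy]‑14‑oxogermacra‑1(10),4,11(13)‑trien‑12,6‑olide | C=C1C(=O)O[C@@H]2/C=C(/CO[Si](C)(C)C(C)(C)C)CC/C=C(/C=O)[C@H](OC(C)=O)[C@@H](OC(=O)[C@@H](C)CC)[C@@H]12 | intermediate
26 | (1(10)E,4E,6R,7S,8S,9S)‑9‑acetoxy‑15‑hydroxy‑8‑[(2S)‑2‑methylbutanoyloxy]‑14‑oxogermacra‑1(10),4,11(13)‑trien‑12,6‑olide (CNP0247637.6) | C=C1C(=O)O[C@@H]2/C=C(/CO)CC/C=C(/C=O)[C@H](OC(C)=O)[C@@H](OC(=O)[C@@H](C)CC)[C@@H]12 | target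

Total step count: 17. Longest linear sequence: 16 steps (steps 1–6 and 8–17, from 1 to 26); step 7 is the one‑step side branch.

Steps most likely to fail

1. Step 10 (key step). What may go wrong: migratory insertion on the diene face syn to the C8 silyloxy group, which would give the wrong configuration at C7 and, with it, at C6. Fallback, setting out from 15 and coming back at 22: C8 is carried through the annulation in its epimeric form as a stereochemical relay and is inverted when the ester is introduced. Oxidation of 15 with MnO2 should give the dienone F1. Chelation‑controlled reduction with Zn(BH4)2 (chelate between the ketone and the C9 methoxymethoxy oxygen) should give the 8,9‑anti alcohol F2. Silylation (TESCl, imidazole) should give its triethylsilyl ether F3. The annulation with 17 under the conditions of step 10, with the same intrinsic facial preference now leading to 6R,7S, should give the 8‑epi lactone F4. Ring‑closing metathesis as in step 11 should give the macrocycle F5, and methanolysis (PPTS, MeOH) the 8R alcohol F6. Mitsunobu esterification of F6 with 21 (PPh3, diisopropyl azodicarboxylate, toluene, 0 °C) should install the 2‑methylbutanoate with inversion at C8 and give 22.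

2. Step 11. What may go wrong: slow ring closure at the hindered 1,1‑disubstituted C10 alkene, so that intermolecular metathesis of the terminal alkene (oligomerisation) prevails. Fallback, setting out from 18 and coming back at 23: ring closure is postponed until O9 and O14 are free, so that a free allylic hydroxyl group next to C10 assists metathesis and the olefin is less shielded. Methanolysis of 18 (PPTS, MeOH, 0 °C) should give the alcohol F7. Steglich esterification with 21 (DCC, DMAP) should give the ester F8. Cleavage of both MOM ethers with Me2BBr (CH2Cl2, −78 °C) should give the acyclic diol F9. Ring‑closing metathesis of F9 (second‑generation Hoveyda–Grubbs catalyst, 1,4‑benzoquinone, toluene, 1 mM, 80 °C) should give the macrocyclic diol 23.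

3. Step 8. What may go wrong: incomplete or non‑selective lithiation of the 2‑substituted allyl ether and loss of the cis geometry of the allylborane, so that diastereo‑ and enantioselectivity erode. Fallback, setting out from 10 and coming back at 16: the two stereocentres are set by an Evans syn‑glycolate aldol reaction and the 1,1‑disubstituted alkene is built afterwards. Acylation of (R)‑4‑benzyloxazolidin‑2‑one with (methoxymethoxy)acetyl chloride (BuLi, THF, −78 °C) gives the imide F10. Its dibutylboron enolate (Bu2BOTf, Et3N, CH2Cl2, −78 °C) should add to 10 to give the syn‑aldol adduct F11. Transamination (MeNHOMe·HCl, AlMe3, CH2Cl2, 0 °C) should give the Weinreb amide F12, and silylation (TESCl, imidazole) its triethylsilyl ether F13. Addition of MOMOCH2Li (from Bu3SnCH2OMOM and BuLi, THF, −78 °C) should give the ketone F14. Wittig methylenation (Ph3PCH3Br, KN(SiMe3)2, THF, −78 to 0 °C) should then give 16.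

Further compounds

F1 | step 10 | (3S,5E,7E)‑8‑[(tert‑butyldimethylsilyloxy)methyl]‑3‑(methoxymethoxy)‑2‑[(methoxymethoxy)methyl]dodeca‑1,5,7,11‑tetraen‑4‑one | C=CCC/C(CO[Si](C)(C)C(C)(C)C)=C\C=C\C(=O)[C@@H](OCOC)C(=C)COCOC
F2 | step 10 | (3S,4R,5E,7E)‑8‑[(tert‑butyldimethylsilyloxy)methyl]‑3‑(methoxymethoxy)‑2‑[(methoxymethoxy)methyl]dodeca‑1,5,7,11‑tetraen‑4‑ol (C8 epimer of 15) | C=CCC/C(CO[Si](C)(C)C(C)(C)C)=C\C=C\[C@@H](O)[C@@H](OCOC)C(=C)COCOC
F3 | step 10 | triethylsilyl ether of F2 (C8 epimer of 16) | C=CCC/C(CO[Si](C)(C)C(C)(C)C)=C\C=C\[C@@H](O[Si](CC)(CC)CC)[C@@H](OCOC)C(=C)COCOC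
F4 | step 10 | (4S,5R)‑5‑[(1E)‑2‑[(tert‑butyldimethylsilyloxy)methyl]hexa‑1,5‑dien‑1‑yl]‑4‑[(1R,2S)‑2‑(methoxymethoxy)‑3‑[(methoxymethoxy)methyl]‑1‑(triethylsilyloxy)but‑3‑en‑1‑yl]‑3‑methylideneoxolan‑2‑one (C8 epimer of 18) | C=CCC/C(CO[Si](C)(C)C(C)(C)C)=C\[C@H]1OC(=O)C(=C)[C@@H]1[C@@H](O[Si](CC)(CC)CC)[C@@H](OCOC)C(=C)COCOC
F5 | step 10 | (1(10)Z,4E,6R,7S,8R,9S)‑15‑(tert‑butyldimethylsilyloxy)‑9,14‑bis(methoxymethoxy)‑8‑(triethylsilyloxy)germacra‑1(10),4,11(13)‑trien‑12,6‑olide (C8 epimer of 19) | C=C1C(=O)O[C@@H]2/C=C(/CO[Si](C)(C)C(C)(C)C)CC/C=C(/COCOC)[C@H](OCOC)[C@H](O[Si](CC)(CC)CC)[C@@H]12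
F6 | step 10 | (1(10)Z,4E,6R,7R,8R,9S)‑15‑(tert‑butyldimethylsilyloxy)‑8‑hydroxy‑9,14‑bis(methoxymethoxy)germacra‑1(10),4,11(13)‑trien‑12,6‑olide (C8 epimer of 20) | C=C1C(=O)O[C@@H]2/C=C(/CO[Si](C)(C)C(C)(C)C)CC/C=C(/COCOC)[C@H](OCOC)[C@H](O)[C@@H]12
F7 | step 11 | (4R,5R)‑5‑[(1E)‑2‑[(tert‑butyldimethylsilyloxy)methyl]hexa‑1,5‑dien‑1‑yl]‑4‑[(1S,2S)‑1‑hydroxy‑2‑(methoxymethoxy)‑3‑[(methoxymethoxy)methyl]but‑3‑en‑1‑yl]‑3‑methylideneoxolan‑2‑one | C=CCC/C(CO[Si](C)(C)C(C)(C)C)=C\[C@H]1OC(=O)C(=C)[C@@H]1[C@H](O)[C@@H](OCOC)C(=C)COCOC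
F8 | step 11 | (2S)‑2‑methylbutanoate of F7 at O8 | C=CCC/C(CO[Si](C)(C)C(C)(C)C)=C\[C@H]1OC(=O)C(=C)[C@@H]1[C@H](OC(=O)[C@@H](C)CC)[C@@H](OCOC)C(=C)COCOC
F9 | step 11 | (4S,5R)‑5‑[(1E)‑2‑[(tert‑butyldimethylsilyloxy)methyl]hexa‑1,5‑dien‑1‑yl]‑4‑[(1S,2S)‑2‑hydroxy‑3‑(hydroxymethyl)‑1‑[(2S)‑2‑methylbutanoyloxy]but‑3‑en‑1‑yl]‑3‑methylideneoxolan‑2‑one | C=CCC/C(CO[Si](C)(C)C(C)(C)C)=C\[C@H]1OC(=O)C(=C)[C@@H]1[C@H](OC(=O)[C@@H](C)CC)[C@@H](O)C(=C)CO
F10 | step 8 | (R)‑4‑benzyl‑3‑[(methoxymethoxy)acetyl]oxazolidin‑2‑one | COCOCC(=O)N1[C@H](Cc2ccccc2)COC1=O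
F11 | step 8 | syn‑aldol adduct of F10 and 10 (C8 and C9 configured as in 15, C10 as the imide carbonyl) | C=CCC/C(CO[Si](C)(C)C(C)(C)C)=C\C=C\[C@H](O)[C@@H](OCOC)C(=O)N1[C@H](Cc2ccccc2)COC1=O
F12 | step 8 | N‑methoxy‑N‑methyl amide of the aldol acid (free C8 hydroxyl) | C=CCC/C(CO[Si](C)(C)C(C)(C)C)=C\C=C\[C@H](O)[C@@H](OCOC)C(=O)N(C)OC
F13 | step 8 | triethylsilyl ether of F12 | C=CCC/C(CO[Si](C)(C)C(C)(C)C)=C\C=C\[C@H](O[Si](CC)(CC)CC)[C@@H](OCOC)C(=O)N(C)OC
F14 | step 8 | (methoxymethoxy)methyl ketone from F13 (C10 ketone analogue of 16) | C=CCC/C(CO[Si](C)(C)C(C)(C)C)=C\C=C\[C@H](O[Si](CC)(CC)CC)[C@@H](OCOC)C(=O)COCOC
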